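Ring B is annulated onto an achiral ring A enone in one flask. The feature exploited is that C10 is β and C5 is α to a ring A carbonyl at C4, while the C7 isopropylidene beside the C8 ketone is the masked form of a β-keto ester (C11 = ester carbon). A copper-catalysed enantioselective methyl transfer to C10, Michael addition of the C5 enolate to methyl acrylate (C5–C6) and Dieckmann closure onto the acetate arm (C7–C8) therefore give the trans-decalin diketo ester with C10 and C5 set. The precursor is methyl 2-(3-oxocyclohex-1-en-1-yl)acetate; the C4 ketone later supplies C15, the 3,4-olefin and, by Woodward hydroxylation, the 3β,4β-diol monoacetate.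

Key step: step 2

Remark: eudesmane numbering is used (ring A = C1–C5 and C10, ring B = C5–C10, C14 on C10, C15 on C4); the target is read as 3β-angeloyloxy-4β-acetoxy-5αH-10β-methyl, that is (3S,4R,5R,10R).
Remark: the sense of induction of the copper–ligand pair cannot be fixed on paper; the ligand antipode that gives the 10R (10β-methyl) series is to be used.

Step 1
Reactants: 1 3-ethoxycyclohex-2-en-1-one; 2 methyl acetate
Product: 5 methyl 2-(3-oxocyclohex-1-en-1-yl)acetate, via lithium enolate of methyl acetate 3 (not isolated), via lithium alkoxide adduct 4 (not isolated)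
Conditions: 2, LiN(iPr)2 (LDA), THF, −78 °C; then 1, −78 → 0 °C; then 2 M HCl, 23 °C
Reagents that add atoms: water, O
Why: Stork–Danheiser alkylative carbonyl transposition, in which the ester enolate adds 1,2 to the vinylogous ester carbonyl and aqueous acid then ionises the tertiary allylic alcohol and hydrolyses the enol ether to the 3-substituted enone; no stereocentre is formed.

Step 2
Reactants: 5 methyl 2-(3-oxocyclohex-1-en-1-yl)acetate; 6 trimethylaluminium; 7 methyl acrylate
Product: 11 methyl (5R,10R)-10-methyl-4,8-dioxo-trans-decalin-7-carboxylate (eudesmane numbering; 5α-H; 10β-methyl; C7 enolisable), via dimethylaluminium enolate 8 (not isolated), via lithium aluminate enolate 9 (not isolated), via Michael adduct ester enolate 10 (not isolated)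
Conditions: Cu(OTf)2 (2 mol %), (R)-(1,1′-binaphthalene-2,2′-diyl) N,N-bis[(S)-1-phenylethyl]phosphoramidite (4 mol %), 6 (1.3 equiv), Et2O, −30 °C; then THF, MeLi (1 equiv per Al), −78 °C; 7 (1.1 equiv, slow addition), −78 → 0 °C; then NaOMe (excess), MeOH, 23 °C; aq. HCl
Reagents that add atoms: none
Why: Proposed new method: the copper–phosphoramidite complex transfers methyl from AlMe3 to the β-carbon C10 of 5 and leaves the regiodefined C4–C5 aluminium enolate 8, MeLi turns it into the more nucleophilic aluminate 9, which adds through C5 to 7 (C5–C6), and the ester enolate 10 so formed at C7 attacks the acetate carbonyl C8 and expels methoxide (C7–C8). The closest known reactions are the copper-catalysed asymmetric conjugate addition of AlMe3 to 3-substituted cyclohexenones with trapping of the activated aluminium enolate by carbon electrophiles, and the Michael–Dieckmann annulation of preformed ketone enolates with acrylates; only their union in one flask is new. Ring B closes in the 6-exo-trig mode, the kinetic ester enolate at C7 having only the C8 ester within reach of a six-membered transition state (attack on the C4 ketone would give a four-membered ring). C10 is controlled by the chiral ligand on copper, which selects one face of the planar, achiral enone. C5 is controlled thermodynamically, because the methoxide freed in the closure is consumed by the acidic β-keto ester and added methoxide is therefore used to epimerise the centre α to the C4 ketone; the trans fusion should be preferred since the axial C10 methyl then faces two trigonal carbons (C4 and C8). The step needs methyl transfer without attack on the esters (AlMe3 does not add to esters at this temperature), reaction at C5 and not C3 (secured by generating the enolate through conjugate addition) and one Dieckmann direction (secured by the site of the kinetic ester enolate).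

Step 3
Reactants: 11 methyl (5R,10R)-10-methyl-4,8-dioxo-trans-decalin-7-carboxylate
Product: 13 methyl (5R,10R)-8-(tert-butyldimethylsilyloxy)-10-methyl-4-oxo-trans-octal-7-ene-7-carboxylate (eudesmane numbering), via sodium enolate 12 (not isolated)
Conditions: NaH (1.05 equiv), THF, 0 °C; TBSCl, 0 → 23 °C
Reagents that add atoms: tert-butyldimethylsilyl chloride, CC(C)(C)[Si](C)(C)Cl
Why: Chemoselective enolate O-silylation, since one equivalent of NaH deprotonates only the far more acidic β-keto ester and the hard silyl chloride is taken up at oxygen, which masks C8 and turns the ester into a vinylogous carbonate; C5 and C10 are untouched.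

Step 4
Reactants: 13 methyl (5R,10R)-8-(tert-butyldimethylsilyloxy)-10-methyl-4-oxo-trans-octal-7-ene-7-carboxylate
Product: 15 methyl (5R,10R)-8-(tert-butyldimethylsilyloxy)-10-methyl-4-(trifluoromethanesulfonyloxy)-trans-hexahydronaphthalene-3,7-diene-7-carboxylate (eudesmane numbering; C3=C4 and C7=C8), via potassium enolate 14 (not isolated)
Conditions: KN(SiMe3)2 (1.1 equiv), THF, −78 °C; PhNTf2, −78 → 0 °C
Reagents that add atoms: N-phenylbis(trifluoromethanesulfonimide), O=S(=O)(N(c1ccccc1)S(=O)(=O)C(F)(F)F)C(F)(F)F
Why: Kinetic enolate triflation, in which the bulky amide removes a proton from the C3 methylene and not from the C5 methine next to quaternary C10 (so C5 is not epimerised) and PhNTf2 traps the enolate on oxygen as the 3,4-enol triflate.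

Step 5
Reactants: 15 the 3,4-enol triflate
Product: 16 methyl (5R,10R)-8-(tert-butyldimethylsilyloxy)-4,10-dimethyl-trans-hexahydronaphthalene-3,7-diene-7-carboxylate (eudesmane numbering; 12,13-dinoreudesma-3,7-diene ester)
Conditions: Fe(acac)3 (5 mol %), MeMgBr (1.5 equiv), THF/NMP, −30 → 0 °C
Reagents that add atoms: methylmagnesium bromide, C[Mg]Br
Why: Iron-catalysed Kumada-type cross-coupling of an alkenyl triflate with a Grignard reagent, fast enough at low temperature to spare the deactivated ester and the silyl enol ether; the olefin position is fixed by the triflate and no stereocentre changes.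

Step 6
Reactants: 16 the 4-methyl diene ester
Product: 18 (5R,10R)-eudesma-3,7(11)-dien-8-one, via tertiary carbinol 17 (not isolated)
Conditions: MeLi (4 equiv), CeCl3, THF, −78 → 0 °C; then 1 M HCl, THF, 23 °C
Reagents that add atoms: methyllithium, [Li]C
Why: Double 1,2-addition of the weakly basic methylcerium reagent to the ester gives carbinol 17, and acid then ionises this tertiary allylic alcohol with the push of the silyl enol ether and removes silicon (a vinylogous aldol dehydration), which places the new double bond at C7=C11 in conjugation with C8=O; the 3,4-olefin and C5/C10 are unaffected.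

Step 7
Reactants: 18 (5R,10R)-eudesma-3,7(11)-dien-8-one
Product: 21 (3S,4R,5R,10R)-3β-hydroxy-8-oxoeudesm-7(11)-en-4β-yl acetate, via trans iodoacetate 19 (not isolated), via acetoxonium ion 20 (not isolated)
Conditions: I2 (1.05 equiv), AgOAc (2.2 equiv), AcOH, 23 °C; then AcOH/H2O, 23 → 60 °C
Reagents that add atoms: silver acetate, CC(=O)[O-].[Ag+]; water, O
Why: Woodward cis-hydroxylation, in which acetyl hypoiodite puts iodine on the less hindered α-face of the electron-rich C3=C4 bond (anti to the axial C10 methyl; the conjugated C7=C11 bond is deactivated), acetate opens the iodonium ion trans-diaxially at tertiary C4 to give 19, silver-assisted displacement of the axial 3α-iodide by the neighbouring acetate gives the β-face acetoxonium ion 20, and water collapses it by breaking the equatorial C3–O bond, so that both new C–O bonds are β and the acetate should stay on the axial, tertiary O4.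

Step 8
Reactants: 21 (3S,4R,5R,10R)-3β-hydroxy-8-oxoeudesm-7(11)-en-4β-yl acetate; 22 angelic acid
Product: 24 (3S,4R,5R,10R)-4β-acetoxy-8-oxoeudesm-7(11)-en-3β-yl (Z)-2-methylbut-2-enoate (target CNP0141494.2), via mixed anhydride 23 (not isolated)
Conditions: 22, 2,4,6-trichlorobenzoyl chloride, Et3N, toluene, 23 °C; then 21, toluene, 80 °C
Reagents that add atoms: none
Why: Yamaguchi-type mixed anhydride esterification, in which the equatorial 3β-OH attacks the angeloyl carbonyl of 23 (the 2,6-dichloroaroyl carbonyl is shielded) and the absence of a nucleophilic amine catalyst avoids the addition–elimination path that isomerises angelate to tiglate; no stereocentre is touched.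

Compound list
1 | 3-ethoxycyclohex-2-en-1-one | CCOC1=CC(=O)CCC1 | starting material
2 | methyl acetate | COC(C)=O | starting material
3 | lithium enolate of methyl acetate | [Li+].[O-]C(=C)OC | intermediate
4 | lithium 3-ethoxy-1-(2-methoxy-2-oxoethyl)cyclohex-2-en-1-olate (racemic) | CCOC1=CC([O-])(CC(=O)OC)CCC1.[Li+] | intermediate
5 | methyl 2-(3-oxocyclohex-1-en-1-yl)acetate | COC(=O)CC1=CC(=O)CCC1 | intermediate
6 | trimethylaluminium | C[Al](C)C | starting material
7 | methyl acrylate | C=CC(=O)OC | starting material
8 | dimethylaluminium C4–C5 enolate of the methyl adduct (C10 set, R in this form) | C1CC[C@](C)(CC(=O)OC)C=C1O[Al](C)C | intermediate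
9 | lithium trimethylaluminate of enolate 8 | C1CC[C@](C)(CC(=O)OC)C=C1O[Al-](C)(C)C.[Li+] | intermediate
10 | lithium ester enolate of the C5 Michael adduct (C5 epimers) | C1CC[C@](C)(CC(=O)OC)C(CC=C([O-])OC)C1=O.[Li+] | intermediate
11 | methyl (5R,10R)-10-methyl-4,8-dioxo-trans-decalin-7-carboxylate (eudesmane numbering) | C1CC[C@]2(C)CC(=O)C(C(=O)OC)C[C@H]2C1=O | intermediate
12 | sodium C7–C8 enolate of 11 | C1CC[C@]2(C)CC([O-])=C(C(=O)OC)C[C@H]2C1=O.[Na+] | intermediate
13 | methyl (5R,10R)-8-(tert-butyldimethylsilyloxy)-10-methyl-4-oxo-trans-octal-7-ene-7-carboxylate | C1CC[C@]2(C)CC(O[Si](C)(C)C(C)(C)C)=C(C(=O)OC)C[C@H]2C1=O | intermediate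
14 | potassium C3–C4 enolate of 13 | C1C[C@]2(C)CC(O[Si](C)(C)C(C)(C)C)=C(C(=O)OC)C[C@H]2C([O-])=C1.[K+] | intermediate
15 | 3,4-enol triflate of 13 (5R,10R) | C1C[C@]2(C)CC(O[Si](C)(C)C(C)(C)C)=C(C(=O)OC)C[C@H]2C(OS(=O)(=O)C(F)(F)F)=C1 | intermediate
16 | methyl (5R,10R)-8-(tert-butyldimethylsilyloxy)-4,10-dimethyl-trans-hexahydronaphthalene-3,7-diene-7-carboxylate | C1C[C@]2(C)CC(O[Si](C)(C)C(C)(C)C)=C(C(=O)OC)C[C@H]2C(C)=C1 | intermediate
17 | (5R,10R)-8-(tert-butyldimethylsilyloxy)eudesma-3,7-dien-11-ol | C1C[C@]2(C)CC(O[Si](C)(C)C(C)(C)C)=C(C(C)(C)O)C[C@H]2C(C)=C1 | intermediate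
18 | (5R,10R)-eudesma-3,7(11)-dien-8-one | C1C[C@]2(C)CC(=O)C(=C(C)C)C[C@H]2C(C)=C1 | intermediate
19 | (3R,4R,5R,10R)-3α-iodo-8-oxoeudesm-7(11)-en-4β-yl acetate | I[C@@H]1CC[C@]2(C)CC(=O)C(=C(C)C)C[C@H]2[C@@]1(C)OC(C)=O | intermediate
20 | 3β,4β-fused 2-methyl-1,3-dioxolan-2-ylium acetate of 8-oxoeudesm-7(11)-ene | CC1=[O+][C@H]2CC[C@]3(C)CC(=O)C(=C(C)C)C[C@H]3[C@@]2(C)O1.CC(=O)[O-] | intermediate
21 | (3S,4R,5R,10R)-3β-hydroxy-8-oxoeudesm-7(11)-en-4β-yl acetate | O[C@H]1CC[C@]2(C)CC(=O)C(=C(C)C)C[C@H]2[C@@]1(C)OC(C)=O | intermediate
22 | angelic acid, (Z)-2-methylbut-2-enoic acid | C/C=C(/C)C(=O)O | starting material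
23 | angelic 2,4,6-trichlorobenzoic anhydride | C/C=C(/C)C(=O)OC(=O)c1c(Cl)cc(Cl)cc1Cl | intermediate
24 | (3S,4R,5R,10R)-4β-acetoxy-8-oxoeudesm-7(11)-en-3β-yl angelate | C/C=C(/C)C(=O)O[C@H]1CC[C@]2(C)CC(=O)C(=C(C)C)C[C@H]2[C@@]1(C)OC(C)=O | target

Total step count: 8. Longest linear sequence: 8 steps (1 → 24).

Steps most likely to fail

Step 2 (bears the label). The aluminate enolate may add too slowly to the acrylate, so that the acrylate oligomerises. The doubly activated C9 methylene of 5 may be deprotonated instead of the enone accepting methyl. The C5 epimerisation may stop short of the trans-fused equilibrium, in which case the cis-fused part would be separated and resubmitted to methoxide. The fallback uses known chemistry only, sets out from 5 and returns at 11. The same copper-catalysed methyl addition is run alone and enolate 8 is trapped with TMSOTf to give the isolable silyl enol ether F1. MeLi in THF cleaves F1 to the regiodefined lithium enolate F2, a conventional partner for methyl acrylate at −78 °C (Michael addition to 10, then Dieckmann closure). Equilibration with NaOMe in MeOH as in step 2 then gives 11.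

Step 7. Iodonium formation or opening may take the wrong face or the wrong carbon, electrophilic iodine may attack the enone or C9, and the acetyl group may shift from O4 to O3 during collapse of the orthoacid or on warming. The fallback sets out from 18 and returns at 21. mCPBA (NaHCO3, CH2Cl2, 0 °C) should epoxidise only the isolated trisubstituted olefin from the α-face to give the α-epoxide F3. Acetic acid at 23 °C should open it trans-diaxially at tertiary C4 to give the 3α-hydroxy 4β-acetate F4. Dess–Martin periodinane oxidises the axial alcohol to the 3-ketone F5. NaBH4 in MeOH at −78 °C, delivering hydride axially from the α-face and faster to the saturated ketone than to the hindered enone, should give the equatorial 3β-alcohol 21.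

Step 8. The angeloyl unit may isomerise from Z to E during activation or heating, and the amine base may move the acetyl group from O4 to O3 before acylation. The fallback sets out from 21 and ends at 24. The alcohol is esterified with 2-[bis(2,2,2-trifluoroethoxy)phosphoryl]propanoic acid (DCC, cat. DMAP, CH2Cl2) to give the phosphonopropionate ester F6. Deprotonation with KN(SiMe3)2 and 18-crown-6 in THF at −78 °C gives its potassium salt F7. Z-selective Still–Gennari olefination with acetaldehyde then builds the angelate double bond on the molecule and gives 24.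

Further compounds
F1 | step 2 | methyl 2-[(1R)-1-methyl-3-(trimethylsilyloxy)cyclohex-2-en-1-yl]acetate | COC(=O)C[C@@]1(C)CCCC(O[Si](C)(C)C)=C1
F2 | step 2 | lithium enolate obtained from F1 | COC(=O)C[C@@]1(C)CCCC([O-])=C1.[Li+]
F3 | step 7 | (5R,10R)-3α,4α-epoxyeudesm-7(11)-en-8-one | O1[C@@H]2CC[C@]3(C)CC(=O)C(=C(C)C)C[C@H]3[C@]12C
F4 | step 7 | 3α-hydroxy-8-oxoeudesm-7(11)-en-4β-yl acetate | O[C@@H]1CC[C@]2(C)CC(=O)C(=C(C)C)C[C@H]2[C@@]1(C)OC(C)=O
F5 | step 7 | 3,8-dioxoeudesm-7(11)-en-4β-yl acetate | O=C1CC[C@]2(C)CC(=O)C(=C(C)C)C[C@H]2[C@@]1(C)OC(C)=O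
F6 | step 8 | 4β-acetoxy-8-oxoeudesm-7(11)-en-3β-yl 2-[bis(2,2,2-trifluoroethoxy)phosphoryl]propanoate | CC(P(=O)(OCC(F)(F)F)OCC(F)(F)F)C(=O)O[C@H]1CC[C@]2(C)CC(=O)C(=C(C)C)C[C@H]2[C@@]1(C)OC(C)=O
F7 | step 8 | potassium salt of the phosphonate carbanion of F6 | [K+].C[C-](P(=O)(OCC(F)(F)F)OCC(F)(F)F)C(=O)O[C@H]1CC[C@]2(C)CC(=O)C(=C(C)C)C[C@H]2[C@@]1(C)OC(C)=O
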